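The numbers in the tables are calculated on assumed constants; scatter was added.

If a flask is stopped before its G has levelled off, its reading depends on how many lifetimes it was given, so that count comes first. L, the substrate, goes in portions into Q and X. The steps thought possible are L + X → J, X + Q → E and J + E ⇌ G, with J and E formed on the way to the product G.

| setting | noon | spring | dusk | alder | ash | birch |
|---|---|---|---|---|---|---|
| L | 1 M (in portions, 3) | 1 M (in portions, 3) | 0.50 M (in portions, 3) | 1.0 M (in portions, 3) | 1.0 M (in portions, 3) | 1.0 M (in portions, 3) |
| Q | 0.70 equiv | 0.70 equiv | 0.70 equiv | 0.700 equiv | 0.700 equiv | 0.700 equiv |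
| X | 0.75 equiv | 1.1 equiv | 1.5 equiv | 1.50 equiv | 1.50 equiv | 1.50 equiv |
| temperature | 85 °C | 118 °C | 85 °C | 130 °C | 70 °C | 100 °C |
| remark | run made earlier; portions every 30 min | run made earlier; portions every 30 min | run made earlier; portions every 30 min | the portions of L follow each other after 30 min, the first at the start | the portions of L follow each other after 30 min, the first at the start | the portions of L follow each other after 30 min, the first at the start |
| time |  |  |  | 6.0 h | 6.0 h | 6.0 h |

| noon: time / h | noon: G / % | spring: time / h | spring: G / % | dusk: time / h | dusk: G / % |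
|---|---|---|---|---|---|
| 2.50 | 13.0 | 0.417 | 28.6 | 6.00 | 34.0 |
| 5.00 | 17.1 | 0.833 | 38.6 | 12.0 | 42.3 |
| 10.0 | 23.3 | 2.00 | 42.7 | 20.0 | 42.9 |
| 20.0 | 21.8 | 4.00 | 43.9 | 30.0 | 45.4 |
| 40.0 | 22.8 | 8.00 | 44.9 | 40.0 | 44.7 |

(standard deviation of a reading: 1 percentage point)

- steps thought possible: L + X -> J; X + Q -> E; J + E <-> G

- the flask that comes out highest in amount of G, in percent of the L charged, or "all alike" when all lie within 1.5 percentage points (alder / ash / birch / all alike)
- G at the end, in percent of the L charged, alder
- G at the end, in percent of the L charged, ash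
- G at the end, in percent of the L charged, birch

*What is a lifetime here?* It is the time τ in which the gap between G and its plateau shrinks by a factor e, as in a first-order approach.

*Read one.* Dusk shows G at 34.0% after 6.00 h and 44.7% after 40.0 h, which gives τ = 4.20 h.

*But dusk ran at 0.50 M and ash runs at 1.0 M.* The step into G is bimolecular, so I let τ fall as the charge rises, to 2.10 h.

*And the temperature?* I take rates 3 times slower at 70 °C than at 85 °C, the forecast's figure as well, so ash has τ = 6.29 h.

*Is ash finished, then?* No, since its τ is longer than the 6.0 h allowed. The lifetime number N, the time allowed divided by τ, is 0.953, which puts ash at 61.4% of its plateau. With dusk's plateau as a stand-in, my own figure for ash is 27.5%.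

*Where is that weakest?* G stands at the end of steps in series, while a single exponential has no lag, so my figure leans high.

The forecast names alder, with 63% in alder, 25% in ash and 56% in birch. Its ground is that “The plateaus look like equilibrium and stoichiometry”, with ash treated as a flask still on its way.

The flask gives 66.9% in alder, 20.5% in ash and 59.3% in birch, so alder stands highest.

    L + X → J (k = 0.0164 M⁻¹ min⁻¹, Ea = 82.0 kJ mol⁻¹)
    X + Q → E (k = 0.00519 M⁻¹ min⁻¹, Ea = 90.0 kJ mol⁻¹)
    J + E ⇌ G (K = 7.10 M⁻¹, k = 0.00427 M⁻¹ min⁻¹, Ea = 97.0 kJ mol⁻¹, ΔH = 60.0 kJ mol⁻¹)
    (constants at 70 °C)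

N = 0.953 promised ash 61.4% of its plateau, and ash shows 49.0% of the 41.8% it reaches after 60.0 h. Part of what ash lacks at 6.0 h against that later value goes with the hour of the reading, acting together with the wearing away of X: with X held, ash gives 32.6% at 6.0 h. Birch, taking the factor 3 again from 85 °C to 100 °C, has N = 8.57, and it stands at 59.3% after 6.0 h and 59.3% after 60.0 h.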